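## Structural features

The target is a flavan-4-ol: benzene ring A is fused through C4a–C8a to dihydropyran ring C, which carries the 4-hydroxyphenyl ring B on C2 by a single C–C bond. Ring A is a fully differentiated phloroglucinol, with a free hydroxyl at C5 (peri to C4), a methyl ether at C7, a prenyl chain at C8 next to the ring oxygen O1, and one hydrogen left at C6. The stereocentres C2 and C4 stand in a 1,3-relation across the C3 methylene; (2S,4R) is the 2,4-trans series, with the aryl group equatorial and the C4 hydroxyl axial on the half-chair of ring C. The C4 carbinol is benzylic to a ring with oxygen at both ortho positions and the para position, so acid ionises it to a cation that can epimerise, lose H3 to a flav-3-ene, or alkylate C6 of a second molecule. The prenyl alkene excludes hydrogenolysis and strong acid (chroman formation with a neighbouring phenol), and the 4'-phenol lets base open O1–C2 through a quinone methide. The real difficulty is the absolute configuration at C2, an isolated benzylic ether centre with no neighbouring handle, together with telling apart three phenol oxygens and C8 from C6; C4 needs only relative control. The key step uses the fact that O1–C8a–C4a–C4 with its C4 oxygen is an oxygenated o-quinone methide in disguise and C2–C3 with ring B is a styrene, so ring C is their [4+2] adduct. The same easy ionisation of C4 makes the heterodiene and later corrects C4.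

## Logic of the disconnections

**13 ⇒ 12.** The two aryl O–Si bonds (O5–Si and O4'–Si) are cut last. The silyl ether on O5 is wanted until the end because its bulk holds the C4 oxygen axial and screens C6. Both phenols are hidden by groups that leave in one operation. The forward step must use fluoride that is neither basic enough to open ring C through the 4'-phenoxide nor acidic enough to ionise C4.

**12 ⇒ 11.** The C4–OH bond is traced back to a C4–OMe bond. A methoxy group is what an orthoformate-based annulation leaves at C4, and a benzylic ether with three oxygen donors exchanges by ionisation. The gain is that the C4 configuration need not be fixed when the ring is made, since the exchange is reversible and both C4 epimers converge on the axial alcohol. The forward step needs an acid mild enough to spare the silyl ethers, the prenyl alkene and the C2 ether, and enough water to outrun loss of H3.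

**11 ⇒ 5 + 6 + 7.** O1–C2 and C3–C4 are cut, with the C4 methoxy group assigned to 7. This opens ring C, removes both stereocentres, and splits the molecule into a ring A aldehyde and a ring B styrene of similar size. The forward step must generate the C4-oxygenated o-quinone methide from 5 under an acid that is chiral and weak, and the catalyst must decide which face of the alkene of 6 bonds to O1.

**5 ⇒ 4.** The O–Si bond on the oxygen that becomes O5 is cut. Only the phenol next to the prenyl chain may stay free, because it becomes O1; a free phenol on the other side would lead to the 6-prenyl isomer. Triisopropylsilyl is placed here rather than the smaller tert-butyldimethylsilyl group, for four reasons: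
- it discriminates better between the two ortho phenols;
- it resists the acid of the later steps;
- it screens C6 against Friedel–Crafts attack;
- it strengthens the peri bias at C4.

The forward step must silylate the phenol that has C5–H as its neighbour and not the one wedged between formyl and prenyl.

**4 ⇒ 2 + 3.** The bond from ring carbon C3 of the aldehyde to the prenyl CH2 is cut. Compound 2 is C2-symmetric, so either nucleophilic ring carbon gives the same product and the chain arrives in one step from 3. The forward step needs C-alkylation in preference to O-alkylation and must stop after one prenyl group.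

**2 ⇒ 1.** The O–CH3 bond at the oxygen para to the formyl group is cut. This leads to a cheap commercial trihydroxy aldehyde and, by capping the only unchelated phenoxide, prepares the C-alkylation. The forward step must methylate the para oxygen only.

## Other disconnections considered

**Alternative 1:** The cut removes O1–C2, C2–C3 and the C4–O bond. Ring C is then made from an o-hydroxystyrene of ring A, 4-bromo-2-ethenyl-3-hydroxy-5-methoxyphenyl pivalate A2, and 4-acetoxybenzaldehyde A3. A confined chiral Brønsted acid would condense the phenol of A2 with A3 to an aryl oxocarbenium ion, the vinyl group would attack it (C2–C3), and the C4 benzylic cation would take up water from the axial direction to give (2S,4R)-8-bromo-4-hydroxy-7-methoxyflavan 5-pivalate 4'-acetate A1.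
- In favour: three bonds are formed instead of two. The C4 hydroxyl arrives directly, which is better than the chosen plan with its separate ether exchange. The acyl groups tame both partners (no electron-rich styrene to polymerise, a C2 ether that cannot reopen), and without the prenyl group there is no risk of acid-induced chroman formation. On these points the alternative is the better one.
- Against: the prenyl group must be brought in later by cross-coupling at a bromide flanked by two oxygens, in a molecule with an ionisable C4 carbinol. The 5-pivalate can migrate to the neighbouring C4 hydroxyl, and both esters need base, under which the 4'-phenoxide can open ring C. A2 is itself prone to acid-induced dimerisation, and the acceptor at O5 makes the C4 cation form less readily.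
- Comparison: both plans rest on the same stabilised C4 cation and on an enantioselective acid catalysis without direct precedent, so the risk at the key step is equal. In both, the catalyst sets C2 and thermodynamics sets C4. The alternative is longer by roughly two to three operations (bromination, vinyl installation, late prenylation, deacylation).

**Alternative 2:** Here ring A is cut at C5–C6, C7–C8 and C4a–C5. This leads back to a pyran-fused 3-alkoxycyclobutenone that already holds both stereocentres, (3S,5R)-5-(tert-butyldimethylsilyloxy)-3-[4-(tert-butyldimethylsilyloxy)phenyl]-8-(3-methylbut-2-enyl)-2-oxabicyclo[4.2.0]oct-1(8)-en-7-one A5, and to methoxyacetylene A6. On heating, A5 would open to a vinylketene, add A6 in a [2+2] sense, open again and close by 6π electrocyclisation. Tautomerisation would give the phenol (2S,4R)-4,4'-bis(tert-butyldimethylsilyloxy)-7-methoxy-8-prenylflavan-5-ol A4 (Danheiser benzannulation).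
- In favour: the substitution pattern of ring A is written into the two components, so the three regiochemical questions of the chosen route (which oxygen is methylated, where the prenyl group goes, which phenol is silylated) do not arise. Here the alternative is clearly better. The 5-hydroxyl appears free, the conditions are neutral, and the reaction type is established, which the chosen key step is not.
- Against: A5 is a strained bicyclic vinylogous ester with no close model, and making it with C2 and C4 in place would take many steps. A6 is volatile and unstable. The cyclohexadienone that precedes A4 has the C4 silyloxy group β to its carbonyl, so loss of silanol towards an o-quinone methide competes with tautomerisation. The stereochemical problem is not solved, only moved into the synthesis of A5.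
- Comparison: the two plans are equal in that ring C and its stereocentres pass through the key step unchanged. On step economy the alternative is far behind; it would at least double the step count and is linear where the chosen plan is convergent.

**Alternative 3:** The C4–C4a bond is cut. This leads to an aryl iodide whose ether oxygen carries C2–C3–C4 as a β-aryloxy aldehyde, (3S)-3-[4-(tert-butyldimethylsilyloxy)phenyl]-3-[2-iodo-5-methoxy-6-(3-methylbut-2-enyl)-3-(triisopropylsilyloxy)phenoxy]propanal A8. CrCl2 with catalytic NiCl2 would turn the C–I bond into an aryl–chromium bond (nickel inserts, trivalent chromium takes over the aryl group). This would add to the tethered aldehyde in a 6-exo closure of ring C (Nozaki–Hiyama–Kishi reaction) to give the carbinol A7, which is identical with 12 of the chosen route.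
- In favour: C2 would be set beforehand by established asymmetric carbonyl chemistry, so on precedent for the stereo-defining step this plan is better. The conditions are neutral and tolerate silyl ethers and the prenyl alkene. Because A7 is 12, only the fluoride step follows, one operation fewer after the key step than in the chosen plan.
- Against: A8 requires joining a hindered, doubly ortho-substituted iodophenol to an electron-rich benzylic carbinol with clean inversion, a substitution that tends to leak through the benzylic cation and erode C2. A β-aryloxy aldehyde can expel the phenoxide by elimination. Aryl–chromium formation between two ortho oxygen substituents is slow. The aldehyde must be unmasked without oxidative alkene cleavage because of the prenyl group. C4 arises under kinetic control, so the acid equilibration of step 5 might still be needed.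
- Comparison: both plans close one ring; the alternative forms one bond and one stereocentre in its key step where the chosen step forms two of each. It needs about ten steps in the longest line against six.

Key step: step 4

**Remark (sense of induction):** which hand of the chiral phosphoric acid leads to the 2S series cannot be derived with confidence for this substrate pair; the enantiomer that proves to give 2S is used in step 4.

**Remark (structures):** (2S,4R) is the 2,4-trans flavan-4-ol, and an aldehyde whose free phenol lies next to the prenyl chain maps onto the 8-prenyl flavan; the structures below are consistent with this and needed no correction. The only change of design is triisopropylsilyl in place of tert-butyldimethylsilyl on the ring A oxygen.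

## Route

**Step 1**
Reactants: 1 2,4,6-trihydroxybenzaldehyde
Product: 2 2,6-dihydroxy-4-methoxybenzaldehyde
Conditions: MeI (1.0 equiv), K2CO3 (1.0 equiv), acetone, 0 °C to rt
Reagents that add atoms: methyl iodide, CI
Why: Williamson O-methylation; the para hydroxyl is the most acidic and least hindered phenol, whereas the two ortho hydroxyls flank the formyl group and share its chelate, so one equivalent of base and MeI should react at O4 first and give the symmetric diol 2.

**Step 2**
Reactants: 2 2,6-dihydroxy-4-methoxybenzaldehyde; 3 prenyl bromide
Product: 4 2,6-dihydroxy-4-methoxy-3-(3-methylbut-2-enyl)benzaldehyde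
Conditions: 10% aq KOH, 3 (1.0 equiv) added slowly, 0 °C to rt
Reagents that add atoms: none
Why: C-allylation of an ambident phenoxide; with the unchelated 4-oxygen capped, the remaining phenoxides are chelated to the formyl group and solvated by water, so the soft allylic bromide should be attacked by the ring carbon that is ortho to one oxygen and para to the other. C3 and C5 are equivalent, and keeping 3 limiting should hold back a second prenylation.

**Step 3**
Reactants: 4 2,6-dihydroxy-4-methoxy-3-(3-methylbut-2-enyl)benzaldehyde
Product: 5 2-hydroxy-4-methoxy-3-(3-methylbut-2-enyl)-6-(triisopropylsilyloxy)benzaldehyde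
Conditions: TIPSCl (1.05 equiv), imidazole, DMF, 0 °C
Reagents that add atoms: triisopropylsilyl chloride, CC(C)[Si](Cl)(C(C)C)C(C)C
Why: silylation of a phenol under steric control; the hydroxyl between formyl and prenyl is shielded on both sides and buttressed into the chelate, so the bulky silyl chloride should take the hydroxyl whose other neighbour is C5–H. The remaining phenol is then chelated and should not silylate further.

**Step 4**
Reactants: 5 2-hydroxy-4-methoxy-3-(3-methylbut-2-enyl)-6-(triisopropylsilyloxy)benzaldehyde; 6 4-(tert-butyldimethylsilyloxy)styrene; 7 trimethyl orthoformate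
Product: 11 (2S,4R)-4,7-dimethoxy-8-(3-methylbut-2-enyl)-4'-(tert-butyldimethylsilyloxy)-5-(triisopropylsilyloxy)flavan, via dimethyl acetal 8 (not isolated), via methoxy o-quinone methide 9 (not isolated), via 2,4-cis adduct 10 (not isolated)
Conditions: 3,3'-bis(2,4,6-triisopropylphenyl)-1,1'-binaphthyl-2,2'-diyl hydrogen phosphate (10 mol%, the enantiomer that delivers the 2S series), 7 (1.5 equiv), 6 (3 equiv), toluene, −20 °C to rt
Reagents that add atoms: none
Why: Proposed new method: the phosphoric acid catalyses acetal formation from 5 and 7 to give 8, whose ionisation, assisted by the ortho phenol and the two other ring oxygens, yields the methoxy-substituted o-quinone methide 9 as a hydrogen-bonded ion pair with the chiral phosphate. The electron-rich alkene of 6 adds in an asynchronous inverse-demand oxa-[4+2] reaction: its CH2 terminus bonds to the methide carbon (C3–C4) while the charge developing at the benzylic carbon is taken up by the quinone methide oxygen (O1–C2), so the aryl group can only arrive at C2. Ring C therefore closes by cycloaddition across O1=C8a–C4a=C4, the six-membered ring being completed by the O1–C2 bond. The closest known reaction types are the racemic acid-catalysed union of salicylaldehydes, orthoformates and alkenes to 4-alkoxychromans, the intramolecular [4+2] of alkoxy o-quinone methides formed from salicylaldehydes and alcohols under confined chiral acids, and chiral phosphoric acid [4+2] reactions of o-quinone methides with styrenes. C2 is controlled by the chiral phosphate, which is hydrogen-bonded to the very oxygen that becomes O1 and so selects the enantiotopic face of the alkene that this oxygen attacks. C4 is controlled by thermodynamics: the ether is re-ionised by the acid, so the kinetic cis adduct 10 is expected to drift to 11, in which the methoxy group is axial and clear of the peri silyloxy group while the aryl group stays equatorial, and any 10 that persists converges in step 5. The step needs chemoselectivity for the acetal over the prenyl alkene and the silyl ethers and regioselectivity for O1 next to the prenyl chain; the first is secured by an acid too weak to protonate a trisubstituted alkene or to polymerise 6 at low temperature, the second by the fact that only this phenol is free and that the triisopropylsilyl group screens C6 against Friedel–Crafts attack.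

**Step 5**
Reactants: 11 (2S,4R)-4,7-dimethoxy-8-(3-methylbut-2-enyl)-4'-(tert-butyldimethylsilyloxy)-5-(triisopropylsilyloxy)flavan
Product: 12 (2S,4R)-7-methoxy-8-(3-methylbut-2-enyl)-4'-(tert-butyldimethylsilyloxy)-5-(triisopropylsilyloxy)flavan-4-ol
Conditions: pyridinium p-toluenesulfonate (0.2 equiv), acetone/H2O (4:1), rt
Reagents that add atoms: water, O
Why: acid-catalysed SN1 exchange of an activated benzylic ether (the interconversion of 4-alkoxyflavans and flavan-4-ols); the C4 cation has oxygen donors at both ortho positions and the para position, should form under pyridinium buffering, and is captured by the large excess of water. Capture is reversible, so C4 should settle in the axial 2,4-trans arrangement that avoids the peri silyloxy group (also the product of axial attack on the half-chair cation), whatever the C4 configuration of the ether that enters. C2 is untouched because its cation would have a single donor.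

**Step 6**
Reactants: 12 (2S,4R)-7-methoxy-8-(3-methylbut-2-enyl)-4'-(tert-butyldimethylsilyloxy)-5-(triisopropylsilyloxy)flavan-4-ol
Product: 13 (2S,4R)-4,5,4'-trihydroxy-7-methoxy-8-prenylflavan
Conditions: Bu4NF/AcOH (1:1, 3 equiv), THF, 0 °C; pH 7 work-up
Reagents that add atoms: none
Why: fluoride cleavage of the two aryl silyl ethers; acetic acid keeps the liberated phenols protonated, which should prevent opening of ring C through the 4'-quinone methide, and the medium is never acidic enough to re-ionise C4, so both stereocentres are carried through unchanged.

## Compound list

1 | 2,4,6-trihydroxybenzaldehyde | O=Cc1c(O)cc(O)cc1O | starting material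
2 | 2,6-dihydroxy-4-methoxybenzaldehyde | COc1cc(O)c(C=O)c(O)c1 | intermediate
3 | prenyl bromide (1-bromo-3-methylbut-2-ene) | CC(C)=CCBr | starting material
4 | 2,6-dihydroxy-4-methoxy-3-(3-methylbut-2-enyl)benzaldehyde | COc1cc(O)c(C=O)c(O)c1CC=C(C)C | intermediate
5 | 2-hydroxy-4-methoxy-3-(3-methylbut-2-enyl)-6-(triisopropylsilyloxy)benzaldehyde | COc1cc(O[Si](C(C)C)(C(C)C)C(C)C)c(C=O)c(O)c1CC=C(C)C | intermediate
6 | 4-(tert-butyldimethylsilyloxy)styrene | C=Cc1ccc(O[Si](C)(C)C(C)(C)C)cc1 | starting material
7 | trimethyl orthoformate | COC(OC)OC | starting material
8 | 2-(dimethoxymethyl)-5-methoxy-6-(3-methylbut-2-enyl)-3-(triisopropylsilyloxy)phenol | COc1cc(O[Si](C(C)C)(C(C)C)C(C)C)c(C(OC)OC)c(O)c1CC=C(C)C | intermediate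
9 | 3-methoxy-6-(methoxymethylene)-2-(3-methylbut-2-enyl)-5-(triisopropylsilyloxy)cyclohexa-2,4-dien-1-one (alkene geometry not fixed) | COC=C1C(=O)C(CC=C(C)C)=C(OC)C=C1O[Si](C(C)C)(C(C)C)C(C)C | intermediate
10 | (2S,4S)-4,7-dimethoxy-8-(3-methylbut-2-enyl)-4'-(tert-butyldimethylsilyloxy)-5-(triisopropylsilyloxy)flavan (2,4-cis) | COc1cc(O[Si](C(C)C)(C(C)C)C(C)C)c2c(c1CC=C(C)C)O[C@H](c1ccc(O[Si](C)(C)C(C)(C)C)cc1)C[C@@H]2OC | intermediate
11 | (2S,4R)-4,7-dimethoxy-8-(3-methylbut-2-enyl)-4'-(tert-butyldimethylsilyloxy)-5-(triisopropylsilyloxy)flavan (2,4-trans) | COc1cc(O[Si](C(C)C)(C(C)C)C(C)C)c2c(c1CC=C(C)C)O[C@H](c1ccc(O[Si](C)(C)C(C)(C)C)cc1)C[C@H]2OC | intermediate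
12 | (2S,4R)-7-methoxy-8-(3-methylbut-2-enyl)-4'-(tert-butyldimethylsilyloxy)-5-(triisopropylsilyloxy)flavan-4-ol | COc1cc(O[Si](C(C)C)(C(C)C)C(C)C)c2c(c1CC=C(C)C)O[C@H](c1ccc(O[Si](C)(C)C(C)(C)C)cc1)C[C@H]2O | intermediate
13 | (2S,4R)-4,5,4'-trihydroxy-7-methoxy-8-prenylflavan, i.e. (2S,4R)-2-(4-hydroxyphenyl)-7-methoxy-8-(3-methylbut-2-enyl)chromane-4,5-diol | COc1cc(O)c2c(c1CC=C(C)C)O[C@H](c1ccc(O)cc1)C[C@H]2O | target

## Step count and least certain steps

Total: 6 steps. Longest linear sequence: 6 steps (1 to 13); 3 enters in step 2, and 6 and 7 enter in step 4.

**Step 4 (key step, proposed new method).** The most likely failure is poor facial discrimination at C2, because the styrene has no hydrogen-bond donor to anchor it to the phosphate. Stepwise cationic pathways could also divert material into oligomerisation of 6 or arylation of ring A.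

Fallback, from 5 back to 12, on known reaction types only. Addition of MeMgBr (excess, THF, −78 to 0 °C) to the aldehyde of 5 gives 1-[2-hydroxy-4-methoxy-3-(3-methylbut-2-enyl)-6-(triisopropylsilyloxy)phenyl]ethanol F1, which MnO2 in CH2Cl2 oxidises to the acetophenone 1-[2-hydroxy-4-methoxy-3-(3-methylbut-2-enyl)-6-(triisopropylsilyloxy)phenyl]ethanone F2. Condensation with Me2NCH(OMe)2 in hot toluene gives the enaminone (E)-3-(dimethylamino)-1-[2-hydroxy-4-methoxy-3-(3-methylbut-2-enyl)-6-(triisopropylsilyloxy)phenyl]prop-2-en-1-one F3, which closes on mild acid treatment to the chromone 7-methoxy-8-(3-methylbut-2-enyl)-5-(triisopropylsilyloxy)chromen-4-one F4. Asymmetric conjugate addition of 4-(tert-butyldimethylsilyloxy)phenylboronic acid with Pd(OCOCF3)2 and 4-tert-butyl-2-(2-pyridyl)oxazoline (hand chosen for 2S) in wet 1,2-dichloroethane sets C2 and gives (2S)-7-methoxy-8-(3-methylbut-2-enyl)-4'-(tert-butyldimethylsilyloxy)-5-(triisopropylsilyloxy)flavanone F5. NaBH4 in THF/EtOH at 0 °C reduces the ketone to the 2,4-cis alcohol (2S,4S)-7-methoxy-8-(3-methylbut-2-enyl)-4'-(tert-butyldimethylsilyloxy)-5-(triisopropylsilyloxy)flavan-4-ol F6. Exposure of F6 to the conditions of step 5 should epimerise C4 through the same cation and deliver 12.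

**Step 2.** The most likely failure is alkylation at oxygen and a second C-prenylation, since the phenoxide is ambident and the product is as nucleophilic as 2.

Fallback, from 2 back to 4. Mono-iodination of 2 with N-iodosuccinimide (one equivalent, MeCN, 0 °C) gives 2,6-dihydroxy-3-iodo-4-methoxybenzaldehyde F7. Stille coupling with tributyl(3-methylbut-2-enyl)stannane and Pd(PPh3)4 in DMF then places the prenyl group on the carbon that carried iodine and returns to 4.

**Step 3.** The most likely failure is silylation of the wrong phenol or of both, because the two hydroxyls differ only in their second neighbour.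

Fallback, from 2 back to 5, with the order of events changed so that no discrimination is needed. The symmetric diol 2 is monosilylated (TIPSCl, imidazole, DMF) to 2-hydroxy-4-methoxy-6-(triisopropylsilyloxy)benzaldehyde F8. Its one free phenol is converted under Tsuji–Trost conditions (tert-butyl 2-methylbut-3-en-2-yl carbonate, Pd(PPh3)4, THF, 0 °C) into the tertiary allyl ether 4-methoxy-2-(2-methylbut-3-en-2-yloxy)-6-(triisopropylsilyloxy)benzaldehyde F9. Heating F9 in toluene brings about the aromatic Claisen rearrangement to the only free ortho carbon and gives 5 with the prenyl group next to the free phenol by construction. This detour also bypasses step 2.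

**Step 5.** The most likely failure is loss of the C3 proton from the C4 cation (elimination to the flav-3-ene), attack of C6 of a second molecule on the cation, and incomplete exchange because methanol competes with water.

Fallback, from 11 back to 12, with a sulfur nucleophile interposed. Under the same mild acid in CH2Cl2, excess benzyl mercaptan captures the cation far more efficiently than water and gives (2S,4R)-4-(benzylsulfanyl)-7-methoxy-8-(3-methylbut-2-enyl)-4'-(tert-butyldimethylsilyloxy)-5-(triisopropylsilyloxy)flavan F10. AgBF4 with 2,6-di-tert-butyl-4-methylpyridine in THF/H2O at 0 °C then activates the sulfide thiophilically under non-acidic, irreversible conditions, and water enters axially to give 12.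

## Further compounds

F1 | step 4 | 1-[2-hydroxy-4-methoxy-3-(3-methylbut-2-enyl)-6-(triisopropylsilyloxy)phenyl]ethanol (racemic carbinol) | COc1cc(O[Si](C(C)C)(C(C)C)C(C)C)c(C(C)O)c(O)c1CC=C(C)C
F2 | step 4 | 1-[2-hydroxy-4-methoxy-3-(3-methylbut-2-enyl)-6-(triisopropylsilyloxy)phenyl]ethanone | COc1cc(O[Si](C(C)C)(C(C)C)C(C)C)c(C(C)=O)c(O)c1CC=C(C)C
F3 | step 4 | (E)-3-(dimethylamino)-1-[2-hydroxy-4-methoxy-3-(3-methylbut-2-enyl)-6-(triisopropylsilyloxy)phenyl]prop-2-en-1-one | COc1cc(O[Si](C(C)C)(C(C)C)C(C)C)c(C(=O)/C=C/N(C)C)c(O)c1CC=C(C)C
F4 | step 4 | 7-methoxy-8-(3-methylbut-2-enyl)-5-(triisopropylsilyloxy)chromen-4-one | COc1cc(O[Si](C(C)C)(C(C)C)C(C)C)c2c(c1CC=C(C)C)OC=CC2=O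
F5 | step 4 | (2S)-7-methoxy-8-(3-methylbut-2-enyl)-4'-(tert-butyldimethylsilyloxy)-5-(triisopropylsilyloxy)flavanone | COc1cc(O[Si](C(C)C)(C(C)C)C(C)C)c2c(c1CC=C(C)C)O[C@H](c1ccc(O[Si](C)(C)C(C)(C)C)cc1)CC2=O
F6 | step 4 | (2S,4S)-7-methoxy-8-(3-methylbut-2-enyl)-4'-(tert-butyldimethylsilyloxy)-5-(triisopropylsilyloxy)flavan-4-ol (2,4-cis) | COc1cc(O[Si](C(C)C)(C(C)C)C(C)C)c2c(c1CC=C(C)C)O[C@H](c1ccc(O[Si](C)(C)C(C)(C)C)cc1)C[C@@H]2O
F7 | step 2 | 2,6-dihydroxy-3-iodo-4-methoxybenzaldehyde | COc1cc(O)c(C=O)c(O)c1I
F8 | step 3 | 2-hydroxy-4-methoxy-6-(triisopropylsilyloxy)benzaldehyde | COc1cc(O)c(C=O)c(O[Si](C(C)C)(C(C)C)C(C)C)c1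
F9 | step 3 | 4-methoxy-2-(2-methylbut-3-en-2-yloxy)-6-(triisopropylsilyloxy)benzaldehyde | COc1cc(OC(C)(C)C=C)c(C=O)c(O[Si](C(C)C)(C(C)C)C(C)C)c1
F10 | step 5 | (2S,4R)-4-(benzylsulfanyl)-7-methoxy-8-(3-methylbut-2-enyl)-4'-(tert-butyldimethylsilyloxy)-5-(triisopropylsilyloxy)flavan | COc1cc(O[Si](C(C)C)(C(C)C)C(C)C)c2c(c1CC=C(C)C)O[C@H](c1ccc(O[Si](C)(C)C(C)(C)C)cc1)C[C@H]2SCc1ccccc1
A1 | alternative 1 | (2S,4R)-8-bromo-4-hydroxy-7-methoxyflavan 5-pivalate 4'-acetate | COc1cc(OC(=O)C(C)(C)C)c2c(c1Br)O[C@H](c1ccc(OC(C)=O)cc1)C[C@H]2O
A2 | alternative 1 | 4-bromo-2-ethenyl-3-hydroxy-5-methoxyphenyl pivalate | C=Cc1c(OC(=O)C(C)(C)C)cc(OC)c(Br)c1O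
A3 | alternative 1 | 4-acetoxybenzaldehyde | CC(=O)Oc1ccc(C=O)cc1
A4 | alternative 2 | (2S,4R)-4,4'-bis(tert-butyldimethylsilyloxy)-7-methoxy-8-prenylflavan-5-ol | COc1cc(O)c2c(c1CC=C(C)C)O[C@H](c1ccc(O[Si](C)(C)C(C)(C)C)cc1)C[C@H]2O[Si](C)(C)C(C)(C)C
A5 | alternative 2 | (3S,5R)-5-(tert-butyldimethylsilyloxy)-3-[4-(tert-butyldimethylsilyloxy)phenyl]-8-(3-methylbut-2-enyl)-2-oxabicyclo[4.2.0]oct-1(8)-en-7-one (C6 not defined) | O=C1C(CC=C(C)C)=C2O[C@H](c3ccc(O[Si](C)(C)C(C)(C)C)cc3)C[C@@H](O[Si](C)(C)C(C)(C)C)C21
A6 | alternative 2 | methoxyacetylene | COC#C
A7 | alternative 3 | (2S,4R)-7-methoxy-8-(3-methylbut-2-enyl)-4'-(tert-butyldimethylsilyloxy)-5-(triisopropylsilyloxy)flavan-4-ol (identical with 12) | COc1cc(O[Si](C(C)C)(C(C)C)C(C)C)c2c(c1CC=C(C)C)O[C@H](c1ccc(O[Si](C)(C)C(C)(C)C)cc1)C[C@H]2O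
A8 | alternative 3 | (3S)-3-[4-(tert-butyldimethylsilyloxy)phenyl]-3-[2-iodo-5-methoxy-6-(3-methylbut-2-enyl)-3-(triisopropylsilyloxy)phenoxy]propanal | COc1cc(O[Si](C(C)C)(C(C)C)C(C)C)c(I)c(c1CC=C(C)C)O[C@H](c1ccc(O[Si](C)(C)C(C)(C)C)cc1)CC=O
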